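**Strategy**

Everything rests on cutting the saturated ring at C6–C7 (naphthalene numbering), the CH2–CH2 link between the benzylic stereocentres C5 and C8; because these two ring atoms are unfunctionalised, an alkene formed there leaves no trace after hydrogenation. C5, C8 and side-chain C2′ are therefore installed on an open benzoate as vinyl-bearing arms (asymmetric hydrovinylation; palladium-catalysed allyl–allyl coupling). One metathesis operation on the resulting triene then closes the six-membered ring through C6=C7 and, in the same flask, joins the spare 2′-vinyl group to a chiral pentenyl ester that carries C6′ and the hydrocinnamate. A single hydrogenation finally saturates both alkenes and removes both benzyl groups.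

Key step: step 9

Remark: locants C5–C8 and primed side-chain locants follow the systematic name of the target; (2R)-2-methylpent-4-en-1-ol and (2E)-3-(tributylstannyl)prop-2-en-1-ol are taken as purchasable; the new side-chain alkene is drawn E, its geometry being immaterial because it is hydrogenated.

**Route**

Step 1
Reactants: 1 4-bromo-3,5-dihydroxybenzoic acid
Product: 2 benzyl 3-(benzyloxy)-4-bromo-5-hydroxybenzoate
Conditions: BnBr (2.05 equiv), K2CO3, DMF, 0 to 23 °C
Reagents that add atoms: benzyl bromide, BrCc1ccccc1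
Why: Carboxylate and phenol O-alkylation (Williamson type): with two equivalents of benzyl bromide the acid and one of the two equivalent phenols of symmetric 1 should be benzylated, 2 being the main component of a near-statistical mixture from which bis-ether and diol ester are separated and recycled.

Step 2
Reactants: 2 benzyl 3-(benzyloxy)-4-bromo-5-hydroxybenzoate; 3 vinylboronic acid pinacol ester (2-ethenyl-4,4,5,5-tetramethyl-1,3,2-dioxaborolane)
Product: 4 benzyl 3-(benzyloxy)-4-ethenyl-5-hydroxybenzoate
Conditions: Pd(OAc)2 (3 mol %), SPhos (6 mol %), K3PO4, toluene/H2O 10:1, 85 °C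
Reagents that add atoms: none
Why: Suzuki–Miyaura coupling: the bulky, electron-rich biarylphosphine supports oxidative addition at the doubly ortho-substituted C–Br bond, and the free phenol and the benzyl ester are tolerated under phosphate base.

Step 3
Reactants: 4 benzyl 3-(benzyloxy)-4-ethenyl-5-hydroxybenzoate
Product: 5 benzyl 3-(benzyloxy)-4-ethenyl-5-[(trifluoromethanesulfonyl)oxy]benzoate
Conditions: Tf2O, pyridine, CH2Cl2, 0 °C
Reagents that add atoms: trifluoromethanesulfonic anhydride, O=S(=O)(OS(=O)(=O)C(F)(F)F)C(F)(F)F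
Why: O-Sulfonylation of the phenol turns the remaining oxygen into the cross-coupling handle for the second arm without affecting the styrene.

Step 4
Reactants: 5 benzyl 3-(benzyloxy)-4-ethenyl-5-[(trifluoromethanesulfonyl)oxy]benzoate; 6 ethylene
Product: 7 benzyl 3-(benzyloxy)-4-[(2R)-but-3-en-2-yl]-5-[(trifluoromethanesulfonyl)oxy]benzoate
Conditions: ethylene (1 atm), [Ni(η3-C3H5)Br]2 (2 mol %), binaphthol-derived phosphoramidite of bis(1-phenylethyl)amine (4 mol %, enantiomer giving R), Na[B(3,5-(CF3)2C6H3)4] (4 mol %), CH2Cl2, −70 °C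
Reagents that add atoms: none
Why: Nickel-catalysed asymmetric hydrovinylation of a vinylarene: the cationic nickel hydride adds to the styrene to give a benzylic nickel species, ethylene inserts and β-hydride elimination releases the 3-aryl-1-butene, the chiral phosphoramidite fixing the new benzylic centre (the later C5) as R.

Step 5
Reactants: 7 benzyl 3-(benzyloxy)-4-[(2R)-but-3-en-2-yl]-5-[(trifluoromethanesulfonyl)oxy]benzoate; 8 (2E)-3-(tributylstannyl)prop-2-en-1-ol
Product: 9 benzyl 3-(benzyloxy)-4-[(2R)-but-3-en-2-yl]-5-[(1E)-3-hydroxyprop-1-en-1-yl]benzoate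
Conditions: Pd(PPh3)4 (5 mol %), LiCl (3 equiv), 1,4-dioxane, 100 °C
Reagents that add atoms: none
Why: Stille coupling of an aryl triflate (chloride-assisted oxidative addition and transmetalation) transfers the alkenyl group with retention of its E geometry and tolerates the free alcohol, the ester and the terminal alkene.

Step 6
Reactants: 9 benzyl 3-(benzyloxy)-4-[(2R)-but-3-en-2-yl]-5-[(1E)-3-hydroxyprop-1-en-1-yl]benzoate
Product: 10 benzyl 3-(benzyloxy)-4-[(2R)-but-3-en-2-yl]-5-[(1E)-3-chloroprop-1-en-1-yl]benzoate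
Conditions: NCS, Me2S, CH2Cl2, −20 to 0 °C
Reagents that add atoms: N-chlorosuccinimide, O=C1CCC(=O)N1Cl
Why: Corey–Kim-type chlorination: the alkoxysulfonium ion formed from the allylic alcohol and the NCS–Me2S adduct is displaced by chloride under non-acidic conditions, leaving the terminal alkene and the benzylic stereocentre untouched.

Step 7
Reactants: 10 benzyl 3-(benzyloxy)-4-[(2R)-but-3-en-2-yl]-5-[(1E)-3-chloroprop-1-en-1-yl]benzoate; 11 (E)-crotylboronic acid pinacol ester (2-[(2E)-but-2-en-1-yl]-4,4,5,5-tetramethyl-1,3,2-dioxaborolane)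
Product: 12 benzyl 3-(benzyloxy)-4-[(2R)-but-3-en-2-yl]-5-[(3S,4S)-4-methylhexa-1,5-dien-3-yl]benzoate
Conditions: Pd2(dba)3 (2.5 mol %), (S)-MeO-furyl-BIPHEP (6 mol %; enantiomer giving 3S), CsF, THF/H2O 10:1, 23 °C
Reagents that add atoms: none
Why: Palladium-catalysed enantioselective allyl–allyl cross-coupling: transmetalation of the π-allylpalladium chloride from 10 with 11 gives a bis(η1-allyl)palladium that undergoes branch-selective 3,3′-reductive elimination through a chair-like transition state, the chiral bisphosphine fixing the benzylic centre (later C8) as S and the E geometry of both allyl units relaying the like relationship to the adjacent methyl-bearing centre (later C2′, S).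

Step 8
Reactants: 13 (2R)-2-methylpent-4-en-1-ol; 14 3-phenylpropanoyl chloride
Product: 15 (2R)-2-methylpent-4-en-1-yl 3-phenylpropanoate
Conditions: pyridine, DMAP (cat.), CH2Cl2, 0 to 23 °C
Reagents that add atoms: none
Why: Nucleophilic acyl substitution (DMAP-catalysed acylation of a primary alcohol); the stereocentre of 13, the later C6′, is not involved.

Step 9
Reactants: 12 benzyl 3-(benzyloxy)-4-[(2R)-but-3-en-2-yl]-5-[(3S,4S)-4-methylhexa-1,5-dien-3-yl]benzoate; 15 (2R)-2-methylpent-4-en-1-yl 3-phenylpropanoate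
Product: 17 benzyl (5R,8S)-4-(benzyloxy)-5-methyl-8-[(2S,3E,6R)-6-methyl-7-(3-phenylpropanoyloxy)hept-3-en-2-yl]-5,8-dihydronaphthalene-2-carboxylate, via ring-closed vinyl diene 16 (not isolated)
Conditions: second-generation Grubbs catalyst (5 mol %), 1,4-benzoquinone (10 mol %), CH2Cl2 (0.01 M), 40 °C; then 15 (5 equiv) and a second catalyst charge (5 mol %), 40 °C
Reagents that add atoms: none
Why: The ruthenium alkylidene formed at one benzylic vinyl group of 12 undergoes [2+2] cycloaddition and cycloreversion (metallacyclobutane mechanism) with the other benzylic vinyl group, releasing ethylene and closing the carbocycle through the new C6=C7 bond; this is ring-closing metathesis to a six-membered ring, in which the two terminal alkene carbons are joined while C5, C4a, C8a and C8 are already connected through the arene. The remaining 2′-vinyl group of 16 is then cross-metathesised in the same flask with the terminal alkene of 15, the closest precedents being tandem ring-closing/cross-metathesis sequences on trienes. No stereocentre is created: C5, C8 and C2′ come from steps 4 and 7 and C6′ from 13, and the geometry of the new side-chain alkene is irrelevant because it is hydrogenated. The step needs six- over seven-membered ring closure and ring closure before cross-coupling: the ortho relationship of the two benzylic vinyl groups should make the six-ring closure the fastest intramolecular event, the vicinal vinyl pair on C8/C2′ cannot close (it would give a cyclobutene), and 15 is added only after 12 is consumed. 1,4-Benzoquinone suppresses ruthenium hydride-induced migration of the C6=C7 bond into conjugation, which would endanger C5 or C8.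

Step 10
Reactants: 17 benzyl (5R,8S)-4-(benzyloxy)-5-methyl-8-[(2S,3E,6R)-6-methyl-7-(3-phenylpropanoyloxy)hept-3-en-2-yl]-5,8-dihydronaphthalene-2-carboxylate
Product: 18 (5R,8S)-4-hydroxy-5-methyl-8-[(2S,6R)-6-methyl-7-(3-phenylpropanoyloxy)heptan-2-yl]-5,6,7,8-tetrahydronaphthalene-2-carboxylic acid (CNP0511546.1)
Conditions: H2 (1 atm), 10% Pd/C, EtOAc/EtOH, 23 °C
Reagents that add atoms: none
Why: Heterogeneous catalytic hydrogenation saturates both disubstituted alkenes without creating a stereocentre and hydrogenolyses the benzyl ether and the benzyl ester in the same operation, while the aliphatic 3-phenylpropanoate is inert.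

**Compound list**

1 | 4-bromo-3,5-dihydroxybenzoic acid | OC(=O)c1cc(O)c(Br)c(O)c1 | starting material
2 | benzyl 3-(benzyloxy)-4-bromo-5-hydroxybenzoate | O=C(OCc1ccccc1)c1cc(O)c(Br)c(OCc2ccccc2)c1 | intermediate
3 | vinylboronic acid pinacol ester | C=CB1OC(C)(C)C(C)(C)O1 | starting material
4 | benzyl 3-(benzyloxy)-4-ethenyl-5-hydroxybenzoate | O=C(OCc1ccccc1)c1cc(O)c(C=C)c(OCc2ccccc2)c1 | intermediate
5 | benzyl 3-(benzyloxy)-4-ethenyl-5-[(trifluoromethanesulfonyl)oxy]benzoate | O=C(OCc1ccccc1)c1cc(OS(=O)(=O)C(F)(F)F)c(C=C)c(OCc2ccccc2)c1 | intermediate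
6 | ethylene | C=C | starting material
7 | benzyl 3-(benzyloxy)-4-[(2R)-but-3-en-2-yl]-5-[(trifluoromethanesulfonyl)oxy]benzoate | C[C@H](C=C)c1c(OCc2ccccc2)cc(C(=O)OCc2ccccc2)cc1OS(=O)(=O)C(F)(F)F | intermediate
8 | (2E)-3-(tributylstannyl)prop-2-en-1-ol | CCCC[Sn](CCCC)(CCCC)/C=C/CO | starting material
9 | benzyl 3-(benzyloxy)-4-[(2R)-but-3-en-2-yl]-5-[(1E)-3-hydroxyprop-1-en-1-yl]benzoate | C[C@H](C=C)c1c(OCc2ccccc2)cc(C(=O)OCc2ccccc2)cc1/C=C/CO | intermediate
10 | benzyl 3-(benzyloxy)-4-[(2R)-but-3-en-2-yl]-5-[(1E)-3-chloroprop-1-en-1-yl]benzoate | C[C@H](C=C)c1c(OCc2ccccc2)cc(C(=O)OCc2ccccc2)cc1/C=C/CCl | intermediate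
11 | (E)-crotylboronic acid pinacol ester | C/C=C/CB1OC(C)(C)C(C)(C)O1 | starting material
12 | benzyl 3-(benzyloxy)-4-[(2R)-but-3-en-2-yl]-5-[(3S,4S)-4-methylhexa-1,5-dien-3-yl]benzoate | C=C[C@H](C)[C@H](C=C)c1cc(C(=O)OCc2ccccc2)cc(OCc2ccccc2)c1[C@H](C)C=C | intermediate
13 | (2R)-2-methylpent-4-en-1-ol | C[C@H](CC=C)CO | starting material
14 | 3-phenylpropanoyl chloride | O=C(Cl)CCc1ccccc1 | starting material
15 | (2R)-2-methylpent-4-en-1-yl 3-phenylpropanoate | C[C@H](CC=C)COC(=O)CCc1ccccc1 | intermediate
16 | benzyl (5R,8S)-4-(benzyloxy)-8-[(2S)-but-3-en-2-yl]-5-methyl-5,8-dihydronaphthalene-2-carboxylate (not isolated) | C=C[C@H](C)[C@@H]1C=C[C@@H](C)c2c(OCc3ccccc3)cc(C(=O)OCc3ccccc3)cc21 | intermediate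
17 | benzyl (5R,8S)-4-(benzyloxy)-5-methyl-8-[(2S,3E,6R)-6-methyl-7-(3-phenylpropanoyloxy)hept-3-en-2-yl]-5,8-dihydronaphthalene-2-carboxylate | C[C@H](C/C=C/[C@H](C)[C@@H]1C=C[C@@H](C)c2c(OCc3ccccc3)cc(C(=O)OCc3ccccc3)cc21)COC(=O)CCc1ccccc1 | intermediate
18 | (5R,8S)-4-hydroxy-5-methyl-8-[(2S,6R)-6-methyl-7-(3-phenylpropanoyloxy)heptan-2-yl]-5,6,7,8-tetrahydronaphthalene-2-carboxylic acid | C[C@H](CCC[C@H](C)[C@@H]1CC[C@@H](C)c2c(O)cc(C(=O)O)cc21)COC(=O)CCc1ccccc1 | target

**Step count**

Total steps: 10. Longest linear sequence: 9 (steps 1–7, 9, 10); step 8 is a one-step side branch.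

**Steps most likely to fail, with fallbacks**

Step 4. The styrene of 5 is flanked by two ortho substituents and twisted out of conjugation, so nickel hydride insertion may be slow and facial selectivity poor. The fallback makes the C5 centre by C–CH3 bond formation (copper-catalysed asymmetric allylic substitution) instead of hydrovinylation. It sets out from 2: Tf2O/pyridine should give benzyl 3-(benzyloxy)-4-bromo-5-[(trifluoromethanesulfonyl)oxy]benzoate F1; a bromide-selective Stille coupling with 8 (Pd2(dba)3, P(t-Bu)3, CsF, dioxane) should give benzyl 3-(benzyloxy)-4-[(1E)-3-hydroxyprop-1-en-1-yl]-5-[(trifluoromethanesulfonyl)oxy]benzoate F2; NCS/Me2S should convert it into benzyl 3-(benzyloxy)-4-[(1E)-3-chloroprop-1-en-1-yl]-5-[(trifluoromethanesulfonyl)oxy]benzoate F3; MeMgBr with copper thiophene-2-carboxylate and a chiral binaphthol phosphoramidite (CH2Cl2, −78 °C) should then deliver the branched SN2′ product, which is 7, where the route is rejoined.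

Step 7. The ortho sec-alkyl group may erode branch selectivity and enantio- or diastereocontrol in the 3,3′-reductive elimination, and the relative configuration could depart from the chair model. The fallback is stereodivergent iridium/amine dual catalysis, in which each of the two centres is set by its own catalyst. It sets out from 7: reductive carbonylation (Pd(OAc)2, dppp, CO, Et3SiH, Et3N, DMF, 70 °C) should give benzyl 3-(benzyloxy)-4-[(2R)-but-3-en-2-yl]-5-formylbenzoate F4; CH2=CHMgBr (THF, −78 °C) should give benzyl 3-(benzyloxy)-4-[(2R)-but-3-en-2-yl]-5-(1-hydroxyprop-2-en-1-yl)benzoate F5 as both carbinol epimers; allylation of propanal with F5 ([Ir(cod)Cl]2, chiral phosphoramidite–olefin ligand, diarylprolinol silyl ether, dimethyl hydrogen phosphate, 1,2-dichloroethane, 25 °C) should give benzyl 3-(benzyloxy)-4-[(2R)-but-3-en-2-yl]-5-[(3S,4R)-4-methyl-5-oxopent-1-en-3-yl]benzoate F6; Wittig methylenation (Ph3P=CH2, THF, 0 °C) returns to the route at 12.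

Step 9. Material may be lost to seven-membered ring closure through the 2′-vinyl group, cross-metathesis at the doubly branched vinyl group may stall, and ruthenium hydrides may move the ring alkene into conjugation. The fallback decouples the two events and attaches the side chain without metathesis. It sets out from 12: ring closure alone with first-generation Grubbs catalyst RuCl2(PCy3)2(=CHPh) (CH2Cl2, high dilution, benzoquinone) gives 16, now isolated. The coupling partner (2S)-3-bromo-2-methylpropyl 3-phenylpropanoate F7 is made from commercial (2S)-3-bromo-2-methylpropan-1-ol and 14 (pyridine, CH2Cl2). Hydroboration of the terminal vinyl group of 16 with 9-BBN (THF) should give benzyl (5R,8R)-4-(benzyloxy)-8-[(2S)-4-(9-borabicyclo[3.3.1]nonan-9-yl)butan-2-yl]-5-methyl-5,8-dihydronaphthalene-2-carboxylate F8, and alkyl–alkyl Suzuki coupling with F7 (Pd(OAc)2, PCy3, K3PO4·H2O, THF, 23 °C) should give benzyl (5R,8R)-4-(benzyloxy)-5-methyl-8-[(2S,6R)-6-methyl-7-(3-phenylpropanoyloxy)heptan-2-yl]-5,8-dihydronaphthalene-2-carboxylate F9. Hydrogenation (H2, 10% Pd/C) returns to the route at 18.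

Further compounds
F1 | step 4 | benzyl 3-(benzyloxy)-4-bromo-5-[(trifluoromethanesulfonyl)oxy]benzoate | O=C(OCc1ccccc1)c1cc(OS(=O)(=O)C(F)(F)F)c(Br)c(OCc2ccccc2)c1
F2 | step 4 | benzyl 3-(benzyloxy)-4-[(1E)-3-hydroxyprop-1-en-1-yl]-5-[(trifluoromethanesulfonyl)oxy]benzoate | OC/C=C/c1c(OCc2ccccc2)cc(C(=O)OCc2ccccc2)cc1OS(=O)(=O)C(F)(F)F
F3 | step 4 | benzyl 3-(benzyloxy)-4-[(1E)-3-chloroprop-1-en-1-yl]-5-[(trifluoromethanesulfonyl)oxy]benzoate | ClC/C=C/c1c(OCc2ccccc2)cc(C(=O)OCc2ccccc2)cc1OS(=O)(=O)C(F)(F)F
F4 | step 7 | benzyl 3-(benzyloxy)-4-[(2R)-but-3-en-2-yl]-5-formylbenzoate | C[C@H](C=C)c1c(OCc2ccccc2)cc(C(=O)OCc2ccccc2)cc1C=O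
F5 | step 7 | benzyl 3-(benzyloxy)-4-[(2R)-but-3-en-2-yl]-5-(1-hydroxyprop-2-en-1-yl)benzoate | C[C@H](C=C)c1c(OCc2ccccc2)cc(C(=O)OCc2ccccc2)cc1C(O)C=C
F6 | step 7 | benzyl 3-(benzyloxy)-4-[(2R)-but-3-en-2-yl]-5-[(3S,4R)-4-methyl-5-oxopent-1-en-3-yl]benzoate | O=C[C@H](C)[C@H](C=C)c1cc(C(=O)OCc2ccccc2)cc(OCc2ccccc2)c1[C@H](C)C=C
F7 | step 9 | (2S)-3-bromo-2-methylpropyl 3-phenylpropanoate | C[C@H](CBr)COC(=O)CCc1ccccc1
F8 | step 9 | benzyl (5R,8R)-4-(benzyloxy)-8-[(2S)-4-(9-borabicyclo[3.3.1]nonan-9-yl)butan-2-yl]-5-methyl-5,8-dihydronaphthalene-2-carboxylate | C[C@@H](CCB1C2CCCC1CCC2)[C@@H]1C=C[C@@H](C)c2c(OCc3ccccc3)cc(C(=O)OCc3ccccc3)cc21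
F9 | step 9 | benzyl (5R,8R)-4-(benzyloxy)-5-methyl-8-[(2S,6R)-6-methyl-7-(3-phenylpropanoyloxy)heptan-2-yl]-5,8-dihydronaphthalene-2-carboxylate | C[C@H](CCC[C@H](C)[C@@H]1C=C[C@@H](C)c2c(OCc3ccccc3)cc(C(=O)OCc3ccccc3)cc21)COC(=O)CCc1ccccc1
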